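**Retrosynthetic overview**

- Last disconnections: aqueous acid removes an isobutylidene acetal and a tert-butyl ester; before that, the C2–N bond is made by copper-catalysed amidation of an α-iodoenone with the side-chain primary amide.
- Feature the strategy rests on: ring carbons C4 (tertiary carbinol carrying the 4-carboxybutyl chain), C5 (cis secondary OH), C6 (CH2) and C1 (C=O). This array results when the C4 oxygen of a mirror-symmetric 4-alkyl-4-hydroxycyclohexa-2,5-dienone, lengthened by one aldehyde carbon, adds to one enantiotopic β-carbon; the surviving C2=C3 enone then takes the nitrogen.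
- Ring order: the carbocycle is the benzene ring of a p-alkylphenol (dearomatised); the temporary cis-fused 1,3-dioxolane is closed on it in the key step and opened in the last step.
- Side chain: syn-1,3-dimethyl pair from a lipase-desymmetrised meso diol, isopropyl terminus by copper-catalysed Grignard coupling, E-enamide by Horner–Wadsworth–Emmons olefination.

Key step: step 3

Assumption: the phosphoric acid antipode and the lipase are taken to be those that give the drawn configurations (each sense is to be verified before material is carried on, and a catalyst or enzyme of complementary preference chosen if needed); the acetal carbon is drawn as its exo epimer, and either epimer serves because that centre is erased in the last step.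

**Route**

Step 1
Reactants: 1 5-(4-hydroxyphenyl)pentanoic acid
Product: 2 tert-butyl 5-(4-hydroxyphenyl)pentanoate
Conditions: tert-butyl 2,2,2-trichloroacetimidate (2 equiv), CH2Cl2/cyclohexane, rt, no added acid
Reagents that add atoms: tert-butyl 2,2,2-trichloroacetimidate, CC(C)(C)OC(=N)C(Cl)(Cl)Cl
Why: Imidate esterification, in which the carboxylic acid itself protonates the imidate and captures the tert-butyl cation, whereas the far less acidic phenol needs a Lewis acid to react and should stay free.

Step 2
Reactants: 2 tert-butyl 5-(4-hydroxyphenyl)pentanoate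
Product: 3 tert-butyl 5-(1-hydroxy-4-oxocyclohexa-2,5-dien-1-yl)pentanoate (achiral p-quinol)
Conditions: PhI(OAc)2 (1.2 equiv), MeCN/H2O (3:1), 0 °C
Reagents that add atoms: water, O
Why: Hypervalent-iodine oxidative dearomatisation of a para-alkylphenol, in which the aryloxy-iodane intermediate is attacked by water at the alkylated para carbon to give the 4-hydroxy-dienone; the tert-butyl ester prevents the chain from competing as a nucleophile and tolerates the acetic acid released.

Step 3
Reactants: 3 tert-butyl 5-(1-hydroxy-4-oxocyclohexa-2,5-dien-1-yl)pentanoate; 4 isobutyraldehyde (2-methylpropanal)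
Product: 6 tert-butyl 5-[(2R,3aS,7aR)-2-isopropyl-5-oxo-3a,4-dihydro-1,3-benzodioxol-7a(5H)-yl]pentanoate (cis-fused dioxolane enone), via quinol hemiacetal 5 (not isolated)
Conditions: 4 (3 equiv), TRIP [3,3'-bis(2,4,6-triisopropylphenyl)-1,1'-binaphthyl-2,2'-diyl hydrogen phosphate, 10 mol%, antipode fixed by a pilot run], 4 Å MS, 1,2-dichloroethane, rt → 40 °C
Reagents that add atoms: none
Why: The phosphoric acid catalyses reversible addition of the tertiary C4–OH of 3 to aldehyde 4 to give hemiacetal 5 and then, hydrogen-bonded to the dienone carbonyl and to the hemiacetal OH at once, delivers that oxygen to the β-carbon of one enone arm (hemiacetalisation/oxa-Michael cascade). The closest known reaction type is the chiral-phosphoric-acid-catalysed acetalisation/oxa-Michael desymmetrisation of p-quinols and p-peroxyquinols with aldehydes. The 1,3-dioxolane closes 5-exo-trig, and a three-atom O–C–O bridge can only span C4 and C5 on one face, so the fusion must be cis. C7a (ring C4) and C3a (ring C5) are set together by the catalyst's choice between the two enantiotopic enone arms, while the acetal carbon should settle with the isopropyl group exo and does not matter for the target. The selectivity needed is enantiotopic-group selectivity only: 3 has a mirror plane through C1 and C4, so no regiochemical alternative exists, and the product is directly the mono-enone with C6 as CH2. Base is avoided from here until C2 is substituted, because retro-oxa-Michael opening of 6 would return the achiral dienone and erode the enantiomeric purity.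

Step 4
Reactants: 6 cis-fused dioxolane enone
Product: 7 tert-butyl 5-[(2R,3aS,7aR)-6-iodo-2-isopropyl-5-oxo-3a,4-dihydro-1,3-benzodioxol-7a(5H)-yl]pentanoate (2-iodoenone)
Conditions: I2 (2 equiv), pyridine/CH2Cl2 (1:1), 0 °C → rt, dark; aqueous Na2S2O3 wash
Reagents that add atoms: iodine, II
Why: Johnson α-iodination of an enone, in which pyridine adds reversibly to the β-carbon, the resulting enolate is iodinated at C2 and pyridine is expelled again; with only this weak amine base present, enolisation towards C6 and β-elimination of the acetal oxygen should not compete, and both ring stereocentres are untouched.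

Step 5
Reactants: 8 meso-(cis)-2,4-dimethylglutaric anhydride
Product: 9 meso-2,4-dimethylpentane-1,5-diol
Conditions: LiAlH4, THF, 0 °C → reflux; H2O/aqueous NaOH work-up
Reagents that add atoms: none
Why: Hydride reduction of both anhydride carbonyls to primary alcohols, which is faster than enolisation, so the cis (meso) relationship of the two methyl groups should be carried into the diol.

Step 6
Reactants: 9 meso-2,4-dimethylpentane-1,5-diol
Product: 10 (2R,4S)-5-acetoxy-2,4-dimethylpentan-1-ol
Conditions: Pseudomonas fluorescens lipase (Amano AK), vinyl acetate, THF, rt, stopped at the monoacetate stage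
Reagents that add atoms: vinyl acetate, C=COC(C)=O
Why: Lipase-catalysed enantiotopic-group-selective transesterification of a meso diol, in which the enzyme acylates one of the two mirror-related CH2OH arms and thereby makes both methyl-bearing carbons defined stereocentres at once; tautomerisation of the vinyl alcohol to acetaldehyde makes the acyl transfer irreversible.

Step 7
Reactants: 10 (2R,4S)-5-acetoxy-2,4-dimethylpentan-1-ol
Product: 11 (2S,4R)-2,4-dimethyl-5-(tosyloxy)pentyl acetate
Conditions: TsCl, pyridine, DMAP (cat.), CH2Cl2, 0 °C → rt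
Reagents that add atoms: p-toluenesulfonyl chloride, Cc1ccc(cc1)S(Cl)(=O)=O
Why: Sulfonylation of the free primary alcohol at oxygen, which activates that terminus for substitution without touching either stereocentre or the acetate.

Step 8
Reactants: 11 (2S,4R)-2,4-dimethyl-5-(tosyloxy)pentyl acetate; 12 isopropylmagnesium chloride
Product: 13 (2S,4S)-2,4,6-trimethylheptyl acetate
Conditions: 12 (2.5 equiv, slow addition), Li2CuCl4 (5 mol%), THF, −78 → 0 °C
Reagents that add atoms: none
Why: Kochi-type Li2CuCl4-catalysed sp3–sp3 coupling of a primary tosylate with a Grignard reagent, in which the new C–C bond forms at the achiral CH2 carbon so the neighbouring stereocentre is untouched; at low temperature cuprate displacement should outpace addition to the acetate, and any acetate that is cleaved simply gives alcohol 14, the product of the next step.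

Step 9
Reactants: 13 (2S,4S)-2,4,6-trimethylheptyl acetate
Product: 14 (2S,4S)-2,4,6-trimethylheptan-1-ol
Conditions: K2CO3 (0.2 equiv), MeOH, rt; careful concentration (volatile product)
Reagents that add atoms: none
Why: Base-catalysed transesterification (methanolysis) of a primary acetate, which cannot affect the two non-enolisable stereocentres.

Step 10
Reactants: 14 (2S,4S)-2,4,6-trimethylheptan-1-ol
Product: 15 (2S,4S)-2,4,6-trimethylheptanal
Conditions: Dess–Martin periodinane, NaHCO3, CH2Cl2, 0 °C → rt; crude aldehyde used at once
Reagents that add atoms: none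
Why: Dess–Martin oxidation under buffered, non-enolising conditions, which should deliver the α-methyl aldehyde without epimerisation at C2.

Step 11
Reactants: 15 (2S,4S)-2,4,6-trimethylheptanal; 16 diethyl (carbamoylmethyl)phosphonate
Product: 17 (2E,4S,6S)-4,6,8-trimethylnon-2-enamide
Conditions: 16 (1.3 equiv), LiCl, DBU, MeCN, 0 °C → rt
Reagents that add atoms: none
Why: Horner–Wadsworth–Emmons olefination under Masamune–Roush conditions, in which the lithium-chelated, carboxamide-stabilised phosphonate anion adds reversibly and collapses to the E-alkene, while the weak amine base should leave the α-stereocentre of the aldehyde intact.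

Step 12
Reactants: 7 2-iodoenone; 17 (2E,4S,6S)-4,6,8-trimethylnon-2-enamide
Product: 18 tert-butyl 5-[(2R,3aS,7aR)-2-isopropyl-5-oxo-6-{[(2E,4S,6S)-4,6,8-trimethylnon-2-enoyl]amino}-3a,4-dihydro-1,3-benzodioxol-7a(5H)-yl]pentanoate (fully protected salternamide E)
Conditions: CuI (10 mol%), N,N'-dimethylethylenediamine (20 mol%), K2CO3 (2 equiv, finely ground), toluene, 60 °C, argon
Reagents that add atoms: none
Why: Goldberg-type copper-catalysed amidation of a vinyl iodide with a primary amide, which joins nitrogen to C2 with the double bond left in place; should the acetal oxygen be expelled reversibly under the carbonate base, C4 remains a stereocentre because its two arms now differ, and re-addition can only restore the same cis-fused ring.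

Step 13
Reactants: 18 fully protected salternamide E
Product: 19 salternamide E, 5-[(1R,6S)-1,6-dihydroxy-4-oxo-3-{[(2E,4S,6S)-4,6,8-trimethylnon-2-enoyl]amino}cyclohex-2-en-1-yl]pentanoic acid
Conditions: TFA/H2O (9:1), 0 °C → rt; co-evaporation with toluene; reverse-phase chromatography, no base at any point
Reagents that add atoms: none
Why: Acid hydrolysis of the aldehyde acetal together with acidolysis of the tert-butyl ester (loss of isobutene), both diol oxygens staying on the ring; the 2-amidoenone resists hydrolysis because C-protonation would place a cation next to the ketone, and base is excluded because the liberated β-hydroxy ketone would dehydrate or undergo retro-aldol cleavage.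

**Compound list**

1 | 5-(4-hydroxyphenyl)pentanoic acid | OC(=O)CCCCc1ccc(O)cc1 | starting material
2 | tert-butyl 5-(4-hydroxyphenyl)pentanoate | CC(C)(C)OC(=O)CCCCc1ccc(O)cc1 | intermediate
3 | tert-butyl 5-(1-hydroxy-4-oxocyclohexa-2,5-dien-1-yl)pentanoate | O=C1C=CC(O)(CCCCC(=O)OC(C)(C)C)C=C1 | intermediate
4 | isobutyraldehyde | CC(C)C=O | starting material
5 | tert-butyl 5-{1-[(1R)-1-hydroxy-2-methylpropoxy]-4-oxocyclohexa-2,5-dien-1-yl}pentanoate (quinol hemiacetal) | O=C1C=CC(O[C@@H](O)C(C)C)(CCCCC(=O)OC(C)(C)C)C=C1 | intermediate (not isolated)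
6 | tert-butyl 5-[(2R,3aS,7aR)-2-isopropyl-5-oxo-3a,4-dihydro-1,3-benzodioxol-7a(5H)-yl]pentanoate | O=C1C=C[C@](O2)(CCCCC(=O)OC(C)(C)C)[C@@H](O[C@H]2C(C)C)C1 | intermediate
7 | tert-butyl 5-[(2R,3aS,7aR)-6-iodo-2-isopropyl-5-oxo-3a,4-dihydro-1,3-benzodioxol-7a(5H)-yl]pentanoate | O=C1C(I)=C[C@](O2)(CCCCC(=O)OC(C)(C)C)[C@@H](O[C@H]2C(C)C)C1 | intermediate
8 | meso-(cis)-2,4-dimethylglutaric anhydride | C[C@H]1C[C@@H](C)C(=O)OC1=O | starting material
9 | meso-2,4-dimethylpentane-1,5-diol | OC[C@H](C)C[C@H](C)CO | intermediate
10 | (2R,4S)-5-acetoxy-2,4-dimethylpentan-1-ol | OC[C@H](C)C[C@H](C)COC(C)=O | intermediate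
11 | (2S,4R)-2,4-dimethyl-5-(tosyloxy)pentyl acetate | Cc1ccc(cc1)S(=O)(=O)OC[C@H](C)C[C@H](C)COC(C)=O | intermediate
12 | isopropylmagnesium chloride | CC(C)[Mg]Cl | starting material
13 | (2S,4S)-2,4,6-trimethylheptyl acetate | CC(C)C[C@H](C)C[C@H](C)COC(C)=O | intermediate
14 | (2S,4S)-2,4,6-trimethylheptan-1-ol | CC(C)C[C@H](C)C[C@H](C)CO | intermediate
15 | (2S,4S)-2,4,6-trimethylheptanal | CC(C)C[C@H](C)C[C@H](C)C=O | intermediate
16 | diethyl (carbamoylmethyl)phosphonate | CCOP(=O)(CC(N)=O)OCC | starting material
17 | (2E,4S,6S)-4,6,8-trimethylnon-2-enamide | CC(C)C[C@H](C)C[C@H](C)/C=C/C(N)=O | intermediate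
18 | tert-butyl 5-[(2R,3aS,7aR)-2-isopropyl-5-oxo-6-{[(2E,4S,6S)-4,6,8-trimethylnon-2-enoyl]amino}-3a,4-dihydro-1,3-benzodioxol-7a(5H)-yl]pentanoate | CC(C)C[C@H](C)C[C@H](C)/C=C/C(=O)NC1=C[C@](O2)(CCCCC(=O)OC(C)(C)C)[C@@H](O[C@H]2C(C)C)CC1=O | intermediate
19 | salternamide E | CC(C)C[C@H](C)C[C@H](C)/C=C/C(=O)NC1=C[C@](O)(CCCCC(=O)O)[C@@H](O)CC1=O | target

**Step count and risks**

Total step count: 13. Longest linear sequence: 9 steps (from 8 through steps 5–11, then 12 and 13); the ring fragment needs 4 steps before the union.

Steps most likely to fail: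

1. Step 12 (C2–N coupling). Under the carbonate base, β-elimination of the acetal oxygen with loss of the aldehyde tether, or protodeiodination, may outrun the C–N bond formation at this hindered, electron-poor vinyl iodide. Fallback (sets out from 7 and from 15, returns at 18): the nitrogen is introduced first and the amide bond is made by acylation. Iodoenone 7 is azidated under near-neutral conditions (NaN3, CuI, sodium ascorbate NaC6H7O6, N,N'-dimethylethylenediamine, EtOH/H2O, rt) to tert-butyl 5-[(2R,3aS,7aR)-6-azido-2-isopropyl-5-oxo-3a,4-dihydro-1,3-benzodioxol-7a(5H)-yl]pentanoate F1. Staudinger reduction (PPh3, THF/H2O) then gives the 6-amino analogue, tert-butyl 5-[(2R,3aS,7aR)-6-amino-2-isopropyl-5-oxo-3a,4-dihydro-1,3-benzodioxol-7a(5H)-yl]pentanoate F2. In parallel, aldehyde 15 is olefinated with triethyl phosphonoacetate (LiCl, DBU, MeCN) to ethyl (2E,4S,6S)-4,6,8-trimethylnon-2-enoate F3, saponified (LiOH, THF/H2O) to (2E,4S,6S)-4,6,8-trimethylnon-2-enoic acid F4 and converted with oxalyl chloride and catalytic DMF into (2E,4S,6S)-4,6,8-trimethylnon-2-enoyl chloride F5. Acylation of F2 with F5 (pyridine, CH2Cl2, 0 °C) should give 18.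

2. Step 3 (key desymmetrisation). Hemiacetal formation at the hindered tertiary alcohol may be slow, and discrimination between the two enone arms by the phosphoric acid may be insufficient, so that a weakly selective background cyclisation lowers the enantiomeric purity. Fallback (sets out from 3, returns at 6): the one-carbon tether is replaced by a one-boron tether under bifunctional base catalysis, the known boronic acid hemiester oxa-Michael addition of γ-hydroxy enones. Quinol 3 with PhB(OH)2 and a quinidine- or quinine-derived tertiary-amine thiourea (10–20 mol% of the pseudoenantiomer that gives the required 3aS,7aR configuration, 4 Å MS, toluene, rt) should give the cis-fused boronate tert-butyl 5-[(3aS,7aR)-5-oxo-2-phenyl-3a,4-dihydro-1,3,2-benzodioxaborol-7a(5H)-yl]pentanoate F6. Oxidative B–C cleavage with H2O2 in pH 7 phosphate buffer releases the cis-diol enone tert-butyl 5-[(1R,6S)-1,6-dihydroxy-4-oxocyclohex-2-en-1-yl]pentanoate F7. Acetalisation of F7 with aldehyde 4 (PPTS, MgSO4, CH2Cl2, rt) gives 6, as either acetal epimer.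

3. Step 13 (global deprotection). Hydrolysis of the aldehyde-derived dioxolane may be slow next to the electron-poor ring, and the prolonged exposure to strong aqueous acid may then dehydrate the β-hydroxy ketone. Fallback (sets out from 18, returns at 19): the two groups are removed separately and the acetal is cleaved without hydrolytic acid. Me2BBr (CH2Cl2, −78 °C, quench into pH 7 buffer) opens the acetal through its bromo ether to give tert-butyl 5-[(1R,6S)-1,6-dihydroxy-4-oxo-3-{[(2E,4S,6S)-4,6,8-trimethylnon-2-enoyl]amino}cyclohex-2-en-1-yl]pentanoate F8. The tert-butyl ester, if not already lost, is then removed by brief treatment with TFA/CH2Cl2 at 0 °C to give 19.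

**Further compounds**

F1 | step 12 | tert-butyl 5-[(2R,3aS,7aR)-6-azido-2-isopropyl-5-oxo-3a,4-dihydro-1,3-benzodioxol-7a(5H)-yl]pentanoate | O=C1C(N=[N+]=[N-])=C[C@](O2)(CCCCC(=O)OC(C)(C)C)[C@@H](O[C@H]2C(C)C)C1
F2 | step 12 | tert-butyl 5-[(2R,3aS,7aR)-6-amino-2-isopropyl-5-oxo-3a,4-dihydro-1,3-benzodioxol-7a(5H)-yl]pentanoate | O=C1C(N)=C[C@](O2)(CCCCC(=O)OC(C)(C)C)[C@@H](O[C@H]2C(C)C)C1
F3 | step 12 | ethyl (2E,4S,6S)-4,6,8-trimethylnon-2-enoate | CC(C)C[C@H](C)C[C@H](C)/C=C/C(=O)OCC
F4 | step 12 | (2E,4S,6S)-4,6,8-trimethylnon-2-enoic acid | CC(C)C[C@H](C)C[C@H](C)/C=C/C(=O)O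
F5 | step 12 | (2E,4S,6S)-4,6,8-trimethylnon-2-enoyl chloride | CC(C)C[C@H](C)C[C@H](C)/C=C/C(Cl)=O
F6 | step 3 | tert-butyl 5-[(3aS,7aR)-5-oxo-2-phenyl-3a,4-dihydro-1,3,2-benzodioxaborol-7a(5H)-yl]pentanoate | O=C1C=C[C@](O2)(CCCCC(=O)OC(C)(C)C)[C@@H](OB2c3ccccc3)C1
F7 | step 3 | tert-butyl 5-[(1R,6S)-1,6-dihydroxy-4-oxocyclohex-2-en-1-yl]pentanoate | O=C1C=C[C@](O)(CCCCC(=O)OC(C)(C)C)[C@@H](O)C1
F8 | step 13 | tert-butyl 5-[(1R,6S)-1,6-dihydroxy-4-oxo-3-{[(2E,4S,6S)-4,6,8-trimethylnon-2-enoyl]amino}cyclohex-2-en-1-yl]pentanoate | CC(C)C[C@H](C)C[C@H](C)/C=C/C(=O)NC1=C[C@](O)(CCCCC(=O)OC(C)(C)C)[C@@H](O)CC1=O
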